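The route rests on a retro-[2+2] cut of the cyclobutane ring of the pinane unit (pinane numbering: bridgeheads C1 and C5, CMe2 carbon C6, methylene bridge C7, spiro carbon C2). An acyclic geranic amide bearing a twofold-symmetric pyrrolidine auxiliary is turned into a vinylketeniminium ion whose C7=C1 unit adds across the C5=C6 alkene: C7–C5 and C1–C6 form in one operation, both bridgehead stereocentres are set, the cation-stabilising gem-dimethyl carbon C6 enforces the crossed bicyclo[3.1.1] mode, and C7 is temporarily a carbonyl. Wolff–Kishner removal gives (−)-β-pinene, whose exocyclic alkene captures an acylphloroglucinol o-quinone methide on the face remote from C6, setting spiro centre C2.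

Key step: step 2

Assumption: commercial geranic acid is an E/Z mixture and is drawn as the E isomer; both isomers should converge on the same vinylketeniminium ion in step 2.
Assumption: the sense of induction in step 2 follows the auxiliary enantiomer; both are equally available, and one calibration run settles the choice.

Step 1
Reactants: 1 geranic acid; 2 trans-2,5-dimethylpyrrolidine (whichever enantiomer delivers (1S,5R)-8)
Product: 4 (2E)-1-(trans-2,5-dimethylpyrrolidin-1-yl)-3,7-dimethylocta-2,6-dien-1-one, via geranoyl chloride 3 (not isolated)
Conditions: (COCl)2, cat. DMF, CH2Cl2, 0 °C to rt; then 2, pyridine, CH2Cl2, 0 °C to rt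
Reagents that add atoms: none
Why: Acid chloride formation followed by Schotten–Baumann-type N-acylation of the hindered secondary amine should give the amide cleanly, pyridine (not a trialkylamine) being chosen so that the unsaturated acid chloride is not dehydrohalogenated to a vinylketene; no stereocentre is formed and the auxiliary centres are untouched.

Step 2
Reactants: 4 the geranic amide
Product: 8 (1S,5R)-7,7-dimethyl-2-methylenebicyclo[3.1.1]heptan-6-one, via O-triflyl iminium triflate 5 (not isolated), via vinylketeniminium triflate 6 (not isolated), via cyclobutaniminium triflate 7 (not isolated)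
Conditions: Tf2O, 2,4,6-collidine, ClCH2CH2Cl (high dilution), 0 °C then 80 °C; then aq. NaHCO3, 60 °C
Reagents that add atoms: water (O)
Why: Tf2O O-activates amide 4 to the O-triflyl iminium ion 5, and collidine removes a γ-proton from the C3 methyl group with loss of triflate to give vinylketeniminium ion 6, the nitrogen analogue of a vinylketene. Its electrophilic sp carbon (future C7) is attacked by alkene carbon C5, closing the six-membered ring C7–C1–C2–C3–C4–C5 in a 6-exo mode while positive charge builds at tertiary C6, and C6 then bonds to the enamine carbon C1 to close the four-membered ring C1–C7–C5–C6 (both enamine carbons lie in the new ring), an asynchronous thermal [2+2] of the crossed type that gives cyclobutaniminium ion 7. The closest known reaction type is the intramolecular keteniminium–alkene [2+2] cycloaddition of alkenyl amides carrying twofold-symmetric 2,5-dimethylpyrrolidine auxiliaries, together with the intramolecular vinylketene–alkene cycloaddition that builds the same bicyclo[3.1.1]heptan-6-one skeleton. C1 and C5 arise together, their relative configuration fixed by the bicycle (the one-carbon bridges can only span cis) and their absolute configuration by the auxiliary: the chain attacks the sp carbon in the plane of the C1 substituents, the pyrrolidine ring stands perpendicular to that plane, and C6 should swing to the enamine face away from the ring methyl group that points toward the incoming chain, which for the appropriate amine enantiomer corresponds to the (1S,5R) product. The step needs crossed and not fused regiochemistry, secured by the gem-dimethyl terminus that makes C6 the cation-stabilising end, and it needs the methyl-derived dienyl isomer, secured because only this isomer can cyclise while the deprotonation is reversible. Mild aqueous NaHCO3 hydrolysis should release ketone 8 and the auxiliary, and the bridgehead α-carbons cannot enolise, so the new centres cannot epimerise.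

Step 3
Reactants: 8 (1S,5R)-7,7-dimethyl-2-methylenebicyclo[3.1.1]heptan-6-one
Product: 10 (−)-β-pinene ((1S,5S)-6,6-dimethyl-2-methylenebicyclo[3.1.1]heptane), via hydrazone 9 (not isolated)
Conditions: N2H4·H2O, diethylene glycol, argon, 130 °C; then KOH, 200 °C, product distilled out as it forms
Reagents that add atoms: none
Why: Wolff–Kishner reduction in the Huang-Minlon form should turn the temporary C7 carbonyl into the methylene bridge, hydrazone 9 being formed before KOH is added so that hydroxide meets no free strained ketone, while the non-conjugated exocyclic alkene and both bridgehead stereocentres are not touched.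

Step 4
Reactants: 11 2,4,6-trihydroxytoluene; 12 isovaleryl chloride
Product: 13 1-(2,4,6-trihydroxy-3-methylphenyl)-3-methylbutan-1-one
Conditions: AlCl3, PhNO2, 65 °C; then aq. HCl
Reagents that add atoms: none
Why: Friedel–Crafts acylation of the highly activated ring should give a single monoketone because the two free ring positions are equivalent and the aluminium-chelated product is deactivated toward a second acylation.

Step 5
Reactants: 13 1-(2,4,6-trihydroxy-3-methylphenyl)-3-methylbutan-1-one
Product: 15 grandinol (2,4,6-trihydroxy-3-methyl-5-(3-methylbutanoyl)benzaldehyde), via aryl iminium chloride 14 (not isolated)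
Conditions: POCl3, DMF, EtOAc, 0 °C to rt; then H2O, 60 °C
Reagents that add atoms: N,N-dimethylformamide (CN(C)C=O); water (O)
Why: Vilsmeier–Haack formylation should occur at the only remaining ring position, which is ortho and para to hydroxy groups, and hydrolysis of iminium ion 14 then releases the aldehyde.

Step 6
Reactants: 15 grandinol; 10 (−)-β-pinene
Product: 17 euglobal G3, via o-quinone methide 16 (not isolated)
Conditions: DDQ, MeNO2, 0 °C to rt (DDQ added slowly to 15 and 10)
Reagents that add atoms: none
Why: DDQ abstracts hydride from the benzylic methyl group of 15 to give o-quinone methide 16, which should add to the exocyclic alkene of 10 in an inverse-electron-demand hetero-Diels–Alder reaction that mirrors the presumed biosynthesis, the methide carbon bonding to the terminal CH2 and the carbonyl oxygen to the more substituted C2 from the face opposite the gem-dimethyl bridge, so that the spiro centre is set by substrate control (oxygen syn to the methylene bridge) without a free pinyl cation; closure through the oxygen lying between the methide and the formyl-bearing carbon gives 17.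

Compound list
1 | geranic acid, (2E)-3,7-dimethylocta-2,6-dienoic acid (commercial E/Z mixture, drawn E) | CC(C)=CCC/C(C)=C/C(=O)O | starting material
2 | 2,5-dimethylpyrrolidine (trans, twofold-symmetric; auxiliary stereochemistry not shown here or in 4–7) | CC1CCC(C)N1 | starting material
3 | geranoyl chloride, (2E)-3,7-dimethylocta-2,6-dienoyl chloride | CC(C)=CCC/C(C)=C/C(=O)Cl | intermediate
4 | (2E)-1-(trans-2,5-dimethylpyrrolidin-1-yl)-3,7-dimethylocta-2,6-dien-1-one | CC(C)=CCC/C(C)=C/C(=O)N1C(C)CCC1C | intermediate
5 | O-triflyl iminium triflate of amide 4 (triflyloxy group on the former carbonyl carbon) | CC(C)=CCC/C(C)=C/C(OS(=O)(=O)C(F)(F)F)=[N+]1C(C)CCC1C.[O-]S(=O)(=O)C(F)(F)F | intermediate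
6 | vinylketeniminium triflate (N=C=CH–C(=CH2)– chain ending in the CH=CMe2 alkene) | CC(C)=CCCC(=C)C=C=[N+]1C(C)CCC1C.[O-]S(=O)(=O)C(F)(F)F | intermediate
7 | cyclobutaniminium triflate (iminium of ketone 8 with the auxiliary) | C=C1CC[C@H]2C(=[N+]3C(C)CCC3C)[C@@H]1C2(C)C.[O-]S(=O)(=O)C(F)(F)F | intermediate
8 | (1S,5R)-7,7-dimethyl-2-methylenebicyclo[3.1.1]heptan-6-one | C=C1CC[C@H]2C(=O)[C@@H]1C2(C)C | intermediate
9 | hydrazone of ketone 8 | C=C1CC[C@H]2C(=NN)[C@@H]1C2(C)C | intermediate
10 | (−)-β-pinene, (1S,5S)-6,6-dimethyl-2-methylenebicyclo[3.1.1]heptane | C=C1CC[C@H]2C[C@@H]1C2(C)C | intermediate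
11 | 2,4,6-trihydroxytoluene (2-methylbenzene-1,3,5-triol) | Cc1c(O)cc(O)cc1O | starting material
12 | isovaleryl chloride (3-methylbutanoyl chloride) | CC(C)CC(=O)Cl | starting material
13 | 1-(2,4,6-trihydroxy-3-methylphenyl)-3-methylbutan-1-one | CC(C)CC(=O)c1c(O)cc(O)c(C)c1O | intermediate
14 | aryl iminium chloride (ArCH=NMe2 chloride at the free ring position of 13) | CC(C)CC(=O)c1c(O)c(C)c(O)c(C=[N+](C)C)c1O.[Cl-] | intermediate
15 | grandinol, 2,4,6-trihydroxy-3-methyl-5-(3-methylbutanoyl)benzaldehyde | CC(C)CC(=O)c1c(O)c(C)c(O)c(C=O)c1O | intermediate
16 | o-quinone methide from 15 (exocyclic CH2 in place of the methyl group, ring carbonyl at the oxygen between methide and formyl carbons) | CC(C)CC(=O)C1=C(O)C(=C)C(=O)C(C=O)=C1O | intermediate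
17 | euglobal G3: 5,7-dihydroxy-6-(3-methylbutanoyl)-8-formylchroman spiro-fused at C2 to C2 of the 6,6-dimethylbicyclo[3.1.1]heptane unit (pinane numbering 1R,2R,5S; ring oxygen syn to the methylene bridge) | CC(C)CC(=O)c1c(O)c(C=O)c2c(c1O)CC[C@@]1(CC[C@H]3C[C@@H]1C3(C)C)O2 | target

Total step count: 6
Longest linear sequence: 4 steps (steps 1, 2, 3 and 6; steps 4 and 5 make the aromatic partner separately)

Steps most likely to fail

Step 2 (key step). The auxiliary may discriminate the alkene faces poorly, γ-deprotonation may take place at C4 and not at the methyl group, or the keteniminium ion may oligomerise before it cyclises. The fallback sets out from compound 1 and comes back at compound 8. Acid 1 is converted into geranoyl chloride 3 as in step 1 and added slowly to Et3N in refluxing toluene. Dehydrohalogenation should give the vinylketene F1, which undergoes the same crossed intramolecular [2+2] cycloaddition directly to the racemic ketone F2. The enantiomers are then separated by preparative chromatography on a chiral stationary phase (supercritical CO2, amylose tris(3,5-dimethylphenylcarbamate) phase), and the (1S,5R) enantiomer is carried on as 8.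

Step 6. Ring closure may occur through the other ortho oxygen (the one between the methide and the isovaleryl-bearing carbon), giving the 6-formyl-8-acyl isomer that must be separated. DDQ may also oxidise the alkene, and the acidic hydroquinone may open the cyclobutane. The fallback sets out from compounds 13 and 10 and comes back at compound 17, introducing the formyl group last. DDQ oxidation of 13 in MeNO2 in the presence of 10 should give the formyl-free o-quinone methide F3. In F3 the oxygen para to the ketone is not held in the hydrogen-bonded chelate and is expected to be the more nucleophilic one, as in para-selective O-alkylation of acylphloroglucinols. Hetero-Diels–Alder reaction with 10 should then give the 8-unsubstituted spirochroman F4, from which any isomer is removed at this stage. Vilsmeier–Haack formylation (POCl3, DMF, EtOAc, 0 °C; then aq. NaOAc) at the single free ring position, through the iminium chloride F5, should give 17.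

Step 3. Hydroxide may cleave the strained, non-enolisable cyclobutanone before the hydrazone has formed, strong base may move the exocyclic alkene into the ring, adventitious diimide may reduce the alkene, and the volatile product may be lost. The fallback sets out from compound 8 and comes back at compound 10. NaBH4 in MeOH at 0 °C should give the cyclobutanol F6, whose carbinol configuration is immaterial. NaH, CS2 and then MeI in THF give the xanthate F7. Barton–McCombie deoxygenation (Bu3SnH, AIBN, toluene, 80 °C) should then give 10 under neutral conditions.

Further compounds
F1 | step 2 | vinylketene, 7-methyl-3-methyleneocta-1,6-dien-1-one | CC(C)=CCCC(=C)C=C=O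
F2 | step 2 | racemic 7,7-dimethyl-2-methylenebicyclo[3.1.1]heptan-6-one | C=C1CCC2C(=O)C1C2(C)C
F3 | step 6 | formyl-free o-quinone methide from 13 (ring carbonyl at the oxygen para to the ketone) | CC(C)CC(=O)C1=C(O)C(=C)C(=O)C=C1O
F4 | step 6 | 8-unsubstituted spirochroman (17 lacking the formyl group) | CC(C)CC(=O)c1c(O)cc2c(c1O)CC[C@@]1(CC[C@H]3C[C@@H]1C3(C)C)O2
F5 | step 6 | iminium chloride of F4 at C8 of the chroman | CC(C)CC(=O)c1c(O)c(C=[N+](C)C)c2c(c1O)CC[C@@]1(CC[C@H]3C[C@@H]1C3(C)C)O2.[Cl-]
F6 | step 3 | (1S,5R)-7,7-dimethyl-2-methylenebicyclo[3.1.1]heptan-6-ol (carbinol epimers, configuration at C6 not controlled) | C=C1CC[C@H]2C(O)[C@@H]1C2(C)C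
F7 | step 3 | O-cyclobutyl S-methyl xanthate of F6 | C=C1CC[C@H]2C(OC(=S)SC)[C@@H]1C2(C)C
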